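I began from what the flask cannot change. Whatever X leaves stands in G, so cX + cG holds at the charge, and by the list of suspects each chain begun uses up one D.

| flask | X | D | remark | time |
|---|---|---|---|---|
| amber | 22 mM | 0.85 mM | run made earlier |  |
| blue | 22 mM | 1.3 mM | run made earlier |  |
| green | 44 mM | 1.7 mM | run made earlier |  |
| Saturday's | 22 mM | 1.7 mM |  | 1.0 h |
| Wednesday's | 22 mM | 1.7 mM |  | 0.25 h |

| run | time / min | G / % |
|---|---|---|
| amber | 10.0 | 5.7 |
| amber | 25.0 | 22.4 |
| amber | 50.0 | 46.8 |
| amber | 80.0 | 64.3 |
| blue | 10.0 | 9.7 |
| blue | 25.0 | 32.2 |
| blue | 50.0 | 59.3 |
| blue | 80.0 | 79.1 |
| green | 10.0 | 18.9 |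
| green | 25.0 | 48.2 |
| green | 50.0 | 77.7 |
| green | 80.0 | 91.3 |

(standard deviation of a reading: 1 percentage point)

- the average divides the monomer in chains by the number of chains begun, living and dead together
- the earlier runs were read with a standard deviation of 1 percentage point
- on the list of suspects stand: X + D -> Q + G; X + Q -> G + Q; D -> E
- the earlier runs do not show the number of chains; that part of a forecast is a guess

* which of the two ends with the longer chains by the average number of monomer units in a chain (chains begun, living or dead) ("neither" if they lie within 10%) (Saturday's / Wednesday's / neither)
* average number of monomer units in a chain (chains begun, living or dead) at the end, Saturday's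
* average number of monomer units in a chain (chains begun, living or dead) at the end, Wednesday's

Saturday's and Wednesday's flasks carry the same charges, yet two lengths are asked. That looked contradictory until I took them as one recipe stopped at 1.0 h and at 0.25 h. The length counts monomer already in chains, so the reading to watch at the stop is the conversion x. The charges give the units per charged D, 12.9. The length is x times this ratio, divided by the share of charged D that has begun chains. That share cannot exceed one, so x times the ratio is a floor.

For x I used the logarithm of charged over remaining X, the pseudo-first-order measure, and assumed it proportional to cD at a given time. The readings of amber against blue allowed that: at 80.0 min the ratio of the measures was 0.658, that of the charges of D 0.654. I scaled blue to 1.7 mM and interpolated. 1.18 at 50.0 min and 2.05 at 80.0 min gave x = 76.9% for Saturday's. 0.133 at 10.0 min and 0.508 at 25.0 min gave x = 22.8% for Wednesday's. On these estimated conversions the floors came to 9.92 and 2.94. The early slope of the measure was 0.860 of the late one. Taking that as the ratio of chain counts, I expected Saturday's to be longer by a factor of 2.90.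

The forecast said Saturday's, with 365 (150 to 1500) for Saturday's and 39 (27 to 55) for Wednesday's. It read the time as “D aged alone before X is added, with the run going to full conversion”. I read a run stopped at that time, and there we differ.

Saturday's gave 14.1 and Wednesday's 5.20, so Saturday's was longer, by a factor of 2.71. At 1.00 h Saturday's still held 23.7% of its X, with Q at 1.19 mM. With 12.9 units per charged D, its 76.3% in G gives a floor of 9.84. The length stood above that by a factor of 1.43, the inverse of the 0.700 share of charged D standing as Q.

    X + D → Q + G (k = 0.0511 /M/s)
    X + Q → G + Q, rate k2*[Q]*[X] (k = 0.389 /M/s)
    D → E (k = 3.53 × 10⁻⁴ /s)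

Saturday's recipe with 88 mM of X has a ratio of 51.8, and with 12.5% of its X left, a floor of 45.3. Its computed length was 49.2.

The numbers in the tables are calculated with constants of no real substance, noise included.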